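Stop the clock at 0.500 d: ring reads 22.4% in the amber run and 18.8% in the blue run, so ask what the protic impurity has taken by then.

all flasks: starting material 2.2 M
- amber: protic impurity 0.11 M; run made earlier
- blue: protic impurity 0.44 M; run made earlier
- flask: protic impurity 0.220 M; time 8.0 d

| run | time / d | ring / % |
|---|---|---|
| amber | 0.167 | 12.4 |
| amber | 0.500 | 22.4 |
| amber | 1.67 | 12.5 |
| amber | 5.00 | 0 |
| blue | 0.167 | 11.2 |
| blue | 0.500 | 18.8 |
| blue | 1.67 | 10.2 |
| blue | 5.00 | 0.7 |

(standard deviation of a reading: 0.5 percentage points)

- a reading or a percentage of ring counts all its forms, free or not

* the best time, 8.0 d at the latest, for ring
* the amount of ring, in percent of the starting material charged, at that time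
* earliest time at which at least nineteen twentieths of that best amount are there, in d
* latest time at which they still are, in d

Count turnovers. Suppose each molecule of protic impurity destroys one molecule of starting material and is gone, which makes it the limiting reagent of that quench. Then the toll q, the protic impurity charged per starting material charged, 10.0% in the asked flask, is the share of the charge it can take.

Now solve two extreme flasks. In the fast one, the impurity collects its toll before ring builds up, so the rest of the charge runs on the same clock and every ring reading scales with one minus q. In the slow one, it has taken nothing by the peak, so blue and amber coincide, at a ratio of 1. The fast version asks blue over amber to be 0.842, and the readings at 0.500 d give 0.839, with their scatter. So place the real flask at the fast end. Scaling the amber reading gives my 21.2% at 0.500 d, with the timing left as in amber.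

The forecast, interpolating “between linear and logarithmic in impurity”, says 21.3% at 0.62 d, with the window from 0.44 d to 0.87 d.

The simulation gives 21.4% at 0.640 d, with the window from 0.450 d to 0.878 d.

    starting material → ring (k = 0.0440 h⁻¹)
    2 starting material → open dimer (k = 0.0120 L mol⁻¹ h⁻¹)
    starting material + protic impurity → quenched substrate (k = 0.460 L mol⁻¹ h⁻¹)
    ring → over-reaction product (k = 0.110 h⁻¹)
    starting material + ring ⇌ idle adduct, settled at all times (K = 1.80 L mol⁻¹)

At 0.640 d the asked flask holds 9.99% of quenched substrate, the toll q, and its protic impurity is down to 0.0644% of its own charge. The loss of ring to over-reaction product is the largest single effect on the height: without it the highest ring in the asked flask is 63.9%, not 21.4%. The forecast's height fails only in a run with the impurity's level held up instead of falling, where the highest ring is 14.2%. In the neighbour flask with 0.55 M of starting material, q is 40.0%; with 4.1% of the impurity left at 8.00 d, the count gives 38.4%, and quenched substrate stands at 38.3%.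

The earlier runs and the new flask stem from a simulated flask for substances that don't exist; noise was put on by code.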